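We are asked 5 things about 4 flasks that differ in temperature and in nothing else, so the question is how many powers of ten each temperature buys.

| setting | Saturday's | Tuesday's | west | south | north | north-east |
|---|---|---|---|---|---|---|
| substrate | 37 mM | 37 mM | 37 mM | 37 mM | 37 mM | 37 mM |
| partner | 2.5 equiv | 2.5 equiv | 2.50 equiv | 2.50 equiv | 2.50 equiv | 2.50 equiv |
| free catalyst | 1 mol% | 4 mol% | 2 mol% | 2 mol% | 2 mol% | 2 mol% |
| second catalyst | 5 mol% | 5 mol% | 5 mol% | 5 mol% | 5 mol% | 5 mol% |
| temperature | 15 °C | 42 °C | 50 °C | 35 °C | 65 °C | 20 °C |
| remark | run made earlier | run made earlier |  |  |  |  |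
| time |  |  | 25 h | 25 h | 25 h | 25 h |

| Saturday's: time / h | Saturday's: product / % | Tuesday's: time / h | Tuesday's: product / % |
|---|---|---|---|
| 30.0 | 4 | 5.00 | 24 |
| 60.0 | 8 | 10.0 | 47 |
| 96.0 | 20 | 15.0 | 63 |
| 120 | 28 | 20.0 | 72 |
| 144 | 24 | 25.0 | 78 |
| 192 | 37 | 30.0 | 83 |

(scatter of a reading: 2 percentage points)

* which flask leads in amount of product, in percent of the substrate charged ("all alike" within 1.5 percentage points) (west / south / north / north-east / all alike)
* how much product is there at the end, in percent of the substrate charged: west
* how much product is there at the end, in percent of the substrate charged: south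
* how much product is there at the end, in percent of the substrate charged: north
* how much product is there at the end, in percent of the substrate charged: north-east



We treat the product curve as a pseudo-first-order climb: the dose is the rate constant times the time, and the share made is one minus e to the minus dose. Saturday's last reading gives 0.00241 h⁻¹ and Tuesday's reading at 25.0 h gives 0.0606 h⁻¹, both carrying the scatter. If the rate is proportional to free catalyst, each unit of loading on Tuesday worked 6.29 times as fast as on Saturday. The decade step, the temperature rise that multiplies the rate by 10, then reads 33.8 K.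

Tuesday's dose at 25 h is 1.51. Going to 2 mol% takes off 0.301 of a decade, and each flask then adds its temperature gap from Tuesday over the decade step. Our own reckoning gives west 72.9%, south 37.5%, north 97.3% and north-east 15.6%, so north makes more than any other.

What would have to be true for north not to lead? North stands 0.444 of a decade above west, so at unbroken pace it reaches west's amount after 9.00 h. For north to fall behind west on this reckoning, its pace would have to break off before 9.00 h.

The forecast, with figures somewhat apart from ours, names north with 77% for west, 42% for south, 93% for north and 14% for north-east, adding “The main risk is catalyst death”.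

The flasks give 89.4% for west, 49.6% for south, 98.8% for north and 11.2% for north-east, and north leads.

    substrate + free catalyst ⇌ free catalyst + open intermediate (K = 3.20, k = 47.0 M⁻¹ h⁻¹, Ea = 62.0 kJ mol⁻¹, ΔH = 50.0 kJ mol⁻¹)
    partner + catalyst intermediate → second catalyst + product (k = 9.00 M⁻¹ h⁻¹, Ea = 49.0 kJ mol⁻¹)
    second catalyst + open intermediate ⇌ catalyst intermediate (K = 17.0 M⁻¹, k = 660 M⁻¹ h⁻¹, Ea = 59.0 kJ mol⁻¹, ΔH = 33.0 kJ mol⁻¹)
    partner + second catalyst → spent catalyst (k = 0.160 M⁻¹ h⁻¹, Ea = 59.0 kJ mol⁻¹)
    (constants at 20 °C)

Against our catch-up time of 9.00 h, north at 12.5 h already held 97.7% product, more than the 89.4% of west at its end, with 88.5% of the second catalyst spent. North-east at 250 h, ten times its asked time, has by our reckoning one decade more dose, the same as a rise of one decade step of 33.8 K, which gives 81.6%, yet that flask held 58.1% product, with 91.7% of the second catalyst spent and 31.6% of the substrate charged standing as open intermediate.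

(The readings come from a simulation for an exercise; scatter was added.)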